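**Plan**
Retrosynthesis: cut the ferulate C8–O bond, then the two C11 methyls (ester + MeMgBr), the C8–H bond (ketone reduction), the C10–CH3 bond (enol triflate coupling), and finally both C6–C7 and C9–C10 of the seven-membered ring at once.
Forward: ring A (cyclopentane, C1–C5) comes from 2-methylcyclopent-2-enone; ring B (seven-membered) is closed in one operation by a rhodium-vinylcarbenoid cyclopropanation/Cope rearrangement (formal [4+3]).
Enabling feature: ring B carries its oxygen on C8 between C7 (which bears C11) and C9, i.e. a 2-oxyallyl three-carbon unit at the ester level (a siloxyvinyl diazoacetate), and C10–C1–C5–C6 is a 1,3-diene exocyclic to ring A.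
Helper: C10 is carried as a ketene acetal, then ketone, so the C1=C5 alkene left by the cycloaddition can be moved to C1=C10 (hydride to C5, enol triflate, methyl); the oxygen leaves as triflate.
Stereochemistry: C4 from a Cu-catalysed asymmetric conjugate addition; C5 by hydride delivery anti to the C4 methyl; C7 and C8 together by Ru-BINAP hydrogenation with dynamic kinetic resolution.

Key step: step 6

Remark: locants C1–C15 in the text are guaiane locants (ring fusion C1/C5, methyls on C4 and C10, carbinol carbon C11 on C7, acyloxy on C8); compound names use azulene locants, step 3 calls for the ligand enantiomer that gives the 3S product, and the ligand enantiomer in step 11 is assigned by analogy with simple cyclic substrates.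

**Step 1**
Reactants: 1 methyl acetoacetate
Product: 2 methyl 2-diazo-3-oxobutanoate
Conditions: 4-acetamidobenzenesulfonyl azide, Et3N, MeCN, 0 °C to rt
Reagents that add atoms: 4-acetamidobenzenesulfonyl azide, CC(=O)Nc1ccc(cc1)S(=O)(=O)N=[N+]=[N-]
Why: Regitz diazo transfer to the doubly activated methylene should give the diazo keto ester; no stereocentre is involved.

**Step 2**
Reactants: 2 methyl 2-diazo-3-oxobutanoate
Product: 3 methyl 2-diazo-3-[(triisopropylsilyl)oxy]but-3-enoate
Conditions: iPr3SiOTf, Et3N, CH2Cl2, 0 °C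
Reagents that add atoms: triisopropylsilyl trifluoromethanesulfonate, CC(C)[Si](C(C)C)(C(C)C)OS(=O)(=O)C(F)(F)F
Why: Soft enolisation and O-silylation of the acetyl group should give the siloxyvinyl diazoacetate (vinylcarbenoid precursor); the bulky silyl group is chosen to survive the fluoride step 8.

**Step 3**
Reactants: 4 2-methylcyclopent-2-en-1-one
Product: 6 (3S)-2,3-dimethylcyclopent-1-en-1-yl trifluoromethanesulfonate, via bromomagnesium enolate 5 (not isolated)
Conditions: MeMgBr, Cu(OTf)2 (3 mol %), chiral C2-symmetric imidazolinium salt (carbene ligand precursor, 4 mol %), Et2O, −10 °C; then PhNTf2, THF, −78 °C to rt; aq. NH4Cl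
Reagents that add atoms: methylmagnesium bromide, C[Mg]Br; N-phenylbis(trifluoromethanesulfonimide), FC(F)(F)S(=O)(=O)N(c1ccccc1)S(=O)(=O)C(F)(F)F
Why: Copper-catalysed asymmetric conjugate addition to the α-substituted cyclic enone should set the 3S centre (later C4) under ligand control, and O-sulfonylation of the regiodefined magnesium enolate fixes the double bond between the future C1 and C5.

**Step 4**
Reactants: 6 (3S)-2,3-dimethylcyclopent-1-en-1-yl trifluoromethanesulfonate
Product: 7 methyl (3S)-2,3-dimethylcyclopent-1-ene-1-carboxylate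
Conditions: Pd(OAc)2 (5 mol %), PPh3, CO (1 atm), MeOH, Et3N, DMF, 50 °C
Reagents that add atoms: carbon monoxide, [C-]#[O+]; methanol, CO
Why: Palladium-catalysed alkoxycarbonylation of an enol triflate should install the future C10 at the ester level without touching the allylic stereocentre.

**Step 5**
Reactants: 7 methyl (3S)-2,3-dimethylcyclopent-1-ene-1-carboxylate
Product: 9 {methoxy[(3S)-3-methyl-2-methylidenecyclopentylidene]methoxy}trimethylsilane, via lithium dienolate 8 (not isolated)
Conditions: LDA, THF/DMPU, −78 °C; then Me3SiCl, −78 °C to rt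
Reagents that add atoms: chlorotrimethylsilane, C[Si](C)(C)Cl
Why: Kinetic γ-deprotonation of the enoate at the 2-methyl group, which lies cis to the ester, followed by O-silylation should give the vinylogous silyl ketene acetal with the exocyclic methylene (diene C6=C5–C1=C10), leaving the tertiary C4–H untouched.

**Step 6**
Reactants: 3 methyl 2-diazo-3-[(triisopropylsilyl)oxy]but-3-enoate; 9 {methoxy[(3S)-3-methyl-2-methylidenecyclopentylidene]methoxy}trimethylsilane
Product: 12 methyl (3S)-3-methyl-8-oxo-6-[(triisopropylsilyl)oxy]-1,2,3,4,7,8-hexahydroazulene-5-carboxylate, via cis-divinylcyclopropane 10 (not isolated), via mixed ketal cycloadduct 11 (not isolated)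
Conditions: Rh2(OPiv)4 (1 mol %), hexanes, slow addition of 3 to 9 (1.5 equiv), rt then 60 °C; then 10% aq. citric acid, THF, 0 °C
Reagents that add atoms: none
Why: Dirhodium-catalysed loss of N2 from 3 gives an electrophilic siloxyvinyl carbenoid that cyclopropanates the unsubstituted exocyclic methylene C5=C6 of 9 (carbene carbon C7 to C6), and the push-pull cis-divinylcyclopropane 10 then undergoes a boat-shaped Cope rearrangement that forms C9–C10 and gives the cyclohepta-1,4-diene 11 (C7=C8 enol ether, C1=C5). The closest known reaction type is the tandem cyclopropanation/Cope rearrangement (formal [4+3] cycloaddition) of siloxyvinyl diazoacetates with 1-alkoxy- and siloxy-1,3-dienes. The three-membered ring closes by concerted carbene addition and ring B closes by the [3,3]-sigmatropic shift, a four-atom enlargement of the vinylcyclopropane. No lasting stereocentre is made: C4 is a spectator, the cyclopropane centres vanish in the Cope step, and the C10 ketal centre is erased when citric acid hydrolyses 11 to enone 12. The step needs carbene-site attack at C6 rather than at the ketene acetal or through the vinylogous carbenoid terminus; C6 is the unhindered vinylogous nucleophilic end of the dienyl ketene acetal, the non-polar solvent and carboxylate catalyst favour carbenoid-carbon reactivity, and the donor–acceptor substitution of 10 lets a trans-divinyl isomer open and reclose to the reactive cis form.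

**Step 7**
Reactants: 12 methyl (3S)-3-methyl-8-oxo-6-[(triisopropylsilyl)oxy]-1,2,3,4,7,8-hexahydroazulene-5-carboxylate
Product: 13 methyl (3S,3aS)-3-methyl-8-[(triethylsilyl)oxy]-6-[(triisopropylsilyl)oxy]-1,2,3,3a,4,7-hexahydroazulene-5-carboxylate
Conditions: Et3SiH, RhCl(PPh3)3 (2 mol %), toluene, 70 °C
Reagents that add atoms: triethylsilane, CC[SiH](CC)CC
Why: Rhodium-catalysed 1,4-hydrosilylation of the enone should deliver hydride to C5 from the face opposite the adjacent C4 methyl (H4/H5 cis, 3aS) and place silicon on oxygen, so the enol ether double bond is regiodefined at C10=C1; the β-siloxy acrylate is too electron-rich and hindered to react.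

**Step 8**
Reactants: 13 methyl (3S,3aS)-3-methyl-8-[(triethylsilyl)oxy]-6-[(triisopropylsilyl)oxy]-1,2,3,3a,4,7-hexahydroazulene-5-carboxylate
Product: 14 methyl (3S,3aS)-3-methyl-6-[(triisopropylsilyl)oxy]-8-{[(trifluoromethyl)sulfonyl]oxy}-1,2,3,3a,4,7-hexahydroazulene-5-carboxylate
Conditions: CsF, PhNTf2, DME, rt
Reagents that add atoms: N-phenylbis(trifluoromethanesulfonimide), FC(F)(F)S(=O)(=O)N(c1ccccc1)S(=O)(=O)C(F)(F)F
Why: Fluoride-induced release of the enolate from the more labile triethylsilyl enol ether and immediate O-triflation should give the enol triflate with the regiochemistry fixed in step 7; the triisopropylsilyl enol ether reacts far more slowly and no carbonyl-activated C–H is present to scramble the enolate.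

**Step 9**
Reactants: 14 methyl (3S,3aS)-3-methyl-6-[(triisopropylsilyl)oxy]-8-{[(trifluoromethyl)sulfonyl]oxy}-1,2,3,3a,4,7-hexahydroazulene-5-carboxylate
Product: 15 methyl (3S,3aS)-3,8-dimethyl-6-[(triisopropylsilyl)oxy]-1,2,3,3a,4,7-hexahydroazulene-5-carboxylate
Conditions: MeZnCl, Pd(PPh3)4 (5 mol %), THF, 50 °C
Reagents that add atoms: methylzinc chloride, C[Zn]Cl
Why: Negishi coupling of the enol triflate should install the C10 methyl and leave the tetrasubstituted C1=C10 alkene exactly where the triflate was; ester and silyl enol ether tolerate the organozinc.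

**Step 10**
Reactants: 15 methyl (3S,3aS)-3,8-dimethyl-6-[(triisopropylsilyl)oxy]-1,2,3,3a,4,7-hexahydroazulene-5-carboxylate
Product: 16 methyl (3S,3aS)-3,8-dimethyl-6-oxo-1,2,3,3a,4,5,6,7-octahydroazulene-5-carboxylate (C5 epimers and enol)
Conditions: HF·pyridine, THF, 0 °C
Reagents that add atoms: none
Why: Desilylation of the silyl enol ether with protonation at C7 should release the β-keto ester; the C7 epimer mixture is irrelevant for step 11 and the mild, non-basic medium should keep the β,γ-alkene out of conjugation.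

**Step 11**
Reactants: 16 methyl (3S,3aS)-3,8-dimethyl-6-oxo-1,2,3,3a,4,5,6,7-octahydroazulene-5-carboxylate
Product: 17 methyl (3S,3aS,5S,6S)-6-hydroxy-3,8-dimethyl-1,2,3,3a,4,5,6,7-octahydroazulene-5-carboxylate
Conditions: H2 (80 atm), [RuCl(benzene)((S)-BINAP)]Cl (1 mol %), CH2Cl2, 50 °C
Reagents that add atoms: none
Why: Noyori asymmetric hydrogenation with dynamic kinetic resolution: C7 epimerises through the enol while the (S)-BINAP catalyst reduces one epimer from one carbonyl face, which should give the anti (trans) hydroxy ester with 8S and 7S centres by analogy with 2-alkoxycarbonylcycloalkanones; the tetrasubstituted alkene is not hydrogenated by this catalyst.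

**Step 12**
Reactants: 17 methyl (3S,3aS,5S,6S)-6-hydroxy-3,8-dimethyl-1,2,3,3a,4,5,6,7-octahydroazulene-5-carboxylate
Product: 19 (3S,3aS,5S,6S)-5-(2-hydroxypropan-2-yl)-3,8-dimethyl-1,2,3,3a,4,5,6,7-octahydroazulen-6-ol, via methyl ketone 18 (not isolated)
Conditions: MeMgBr (5 equiv), THF, 0 °C to rt; aq. NH4Cl
Reagents that add atoms: methylmagnesium bromide, C[Mg]Br
Why: Double Grignard addition to the ester of the magnesium β-alkoxide should build the C11 tertiary carbinol; the C7 and C8 centres are not touched.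

**Step 13**
Reactants: 19 (3S,3aS,5S,6S)-5-(2-hydroxypropan-2-yl)-3,8-dimethyl-1,2,3,3a,4,5,6,7-octahydroazulen-6-ol; 20 (E)-3-(4-acetoxy-3-methoxyphenyl)prop-2-enoic acid
Product: 21 (3S,3aS,5S,6S)-5-(2-hydroxypropan-2-yl)-3,8-dimethyl-1,2,3,3a,4,5,6,7-octahydroazulen-6-yl (E)-3-(4-acetoxy-3-methoxyphenyl)prop-2-enoate
Conditions: DCC, DMAP (cat.), CH2Cl2, 0 °C to rt
Reagents that add atoms: none
Why: Steglich esterification should acylate the secondary C8 hydroxyl with retention, the tertiary C11 hydroxyl being too hindered; the phenol is masked as its acetate to prevent self-acylation.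

**Step 14**
Reactants: 21 (3S,3aS,5S,6S)-5-(2-hydroxypropan-2-yl)-3,8-dimethyl-1,2,3,3a,4,5,6,7-octahydroazulen-6-yl (E)-3-(4-acetoxy-3-methoxyphenyl)prop-2-enoate
Product: 22 (3S,3aS,5S,6S)-5-(2-hydroxypropan-2-yl)-3,8-dimethyl-1,2,3,3a,4,5,6,7-octahydroazulen-6-yl (E)-3-(4-hydroxy-3-methoxyphenyl)prop-2-enoate
Conditions: K2CO3 (cat.), MeOH, 0 °C
Reagents that add atoms: none
Why: Base-catalysed transesterification should cleave the aryl acetate much faster than the hindered secondary cinnamate, releasing the phenol without acid that could affect the homoallylic tertiary alcohol.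

**Compound list**
1 | methyl acetoacetate | CC(=O)CC(=O)OC | starting material
2 | methyl 2-diazo-3-oxobutanoate | CC(=O)C(=[N+]=[N-])C(=O)OC | intermediate
3 | methyl 2-diazo-3-[(triisopropylsilyl)oxy]but-3-enoate | COC(=O)C(=[N+]=[N-])C(=C)O[Si](C(C)C)(C(C)C)C(C)C | intermediate
4 | 2-methylcyclopent-2-en-1-one | CC1=CCCC1=O | starting material
5 | bromomagnesium (3S)-2,3-dimethylcyclopent-1-en-1-olate | Br[Mg]OC1=C(C)[C@@H](C)CC1 | intermediate
6 | (3S)-2,3-dimethylcyclopent-1-en-1-yl trifluoromethanesulfonate | FC(F)(F)S(=O)(=O)OC1=C(C)[C@@H](C)CC1 | intermediate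
7 | methyl (3S)-2,3-dimethylcyclopent-1-ene-1-carboxylate | COC(=O)C1=C(C)[C@@H](C)CC1 | intermediate
8 | lithium methoxy[(3S)-3-methyl-2-methylidenecyclopentylidene]methanolate | [Li]OC(OC)=C1CC[C@H](C)C1=C | intermediate
9 | {methoxy[(3S)-3-methyl-2-methylidenecyclopentylidene]methoxy}trimethylsilane | COC(O[Si](C)(C)C)=C1CC[C@H](C)C1=C | intermediate
10 | methyl (7S)-4-[methoxy(trimethylsilyloxy)methylidene]-7-methyl-1-{1-[(triisopropylsilyl)oxy]ethenyl}spiro[2.4]heptane-1-carboxylate (cis-divinylcyclopropane) | COC(=O)C1(C(=C)O[Si](C(C)C)(C(C)C)C(C)C)CC12[C@@H](C)CCC2=C(OC)O[Si](C)(C)C | intermediate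
11 | methyl (3S)-8-methoxy-3-methyl-6-[(triisopropylsilyl)oxy]-8-[(trimethylsilyl)oxy]-1,2,3,4,7,8-hexahydroazulene-5-carboxylate (both C8 epimers) | COC(=O)C1=C(O[Si](C(C)C)(C(C)C)C(C)C)CC(OC)(O[Si](C)(C)C)C2=C(C1)[C@@H](C)CC2 | intermediate
12 | methyl (3S)-3-methyl-8-oxo-6-[(triisopropylsilyl)oxy]-1,2,3,4,7,8-hexahydroazulene-5-carboxylate | COC(=O)C1=C(O[Si](C(C)C)(C(C)C)C(C)C)CC(=O)C2=C(C1)[C@@H](C)CC2 | intermediate
13 | methyl (3S,3aS)-3-methyl-8-[(triethylsilyl)oxy]-6-[(triisopropylsilyl)oxy]-1,2,3,3a,4,7-hexahydroazulene-5-carboxylate | COC(=O)C1=C(O[Si](C(C)C)(C(C)C)C(C)C)CC(O[Si](CC)(CC)CC)=C2CC[C@H](C)[C@@H]2C1 | intermediate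
14 | methyl (3S,3aS)-3-methyl-6-[(triisopropylsilyl)oxy]-8-{[(trifluoromethyl)sulfonyl]oxy}-1,2,3,3a,4,7-hexahydroazulene-5-carboxylate | COC(=O)C1=C(O[Si](C(C)C)(C(C)C)C(C)C)CC(OS(=O)(=O)C(F)(F)F)=C2CC[C@H](C)[C@@H]2C1 | intermediate
15 | methyl (3S,3aS)-3,8-dimethyl-6-[(triisopropylsilyl)oxy]-1,2,3,3a,4,7-hexahydroazulene-5-carboxylate | COC(=O)C1=C(O[Si](C(C)C)(C(C)C)C(C)C)CC(C)=C2CC[C@H](C)[C@@H]2C1 | intermediate
16 | methyl (3S,3aS)-3,8-dimethyl-6-oxo-1,2,3,3a,4,5,6,7-octahydroazulene-5-carboxylate (C5 epimers) | O=C1CC(C)=C2CC[C@H](C)[C@@H]2CC1C(=O)OC | intermediate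
17 | methyl (3S,3aS,5S,6S)-6-hydroxy-3,8-dimethyl-1,2,3,3a,4,5,6,7-octahydroazulene-5-carboxylate | O[C@H]1CC(C)=C2CC[C@H](C)[C@@H]2C[C@@H]1C(=O)OC | intermediate
18 | 1-[(3S,3aS,5S,6S)-6-hydroxy-3,8-dimethyl-1,2,3,3a,4,5,6,7-octahydroazulen-5-yl]ethan-1-one | O[C@H]1CC(C)=C2CC[C@H](C)[C@@H]2C[C@@H]1C(C)=O | intermediate
19 | (3S,3aS,5S,6S)-5-(2-hydroxypropan-2-yl)-3,8-dimethyl-1,2,3,3a,4,5,6,7-octahydroazulen-6-ol | O[C@H]1CC(C)=C2CC[C@H](C)[C@@H]2C[C@@H]1C(C)(C)O | intermediate
20 | (E)-3-(4-acetoxy-3-methoxyphenyl)prop-2-enoic acid | CC(=O)Oc1ccc(/C=C/C(=O)O)cc1OC | starting material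
21 | (3S,3aS,5S,6S)-5-(2-hydroxypropan-2-yl)-3,8-dimethyl-1,2,3,3a,4,5,6,7-octahydroazulen-6-yl (E)-3-(4-acetoxy-3-methoxyphenyl)prop-2-enoate | COc1cc(/C=C/C(=O)O[C@H]2CC(C)=C3CC[C@H](C)[C@@H]3C[C@@H]2C(C)(C)O)ccc1OC(C)=O | intermediate
22 | (3S,3aS,5S,6S)-5-(2-hydroxypropan-2-yl)-3,8-dimethyl-1,2,3,3a,4,5,6,7-octahydroazulen-6-yl (E)-3-(4-hydroxy-3-methoxyphenyl)prop-2-enoate | COc1cc(/C=C/C(=O)O[C@H]2CC(C)=C3CC[C@H](C)[C@@H]3C[C@@H]2C(C)(C)O)ccc1O | target

Total step count: 14
Longest linear sequence: 12 steps (4 to 22, steps 3 to 14)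

**Steps most likely to fail**

Step 6. The dienyl ketene acetal may react through a long-lived zwitterion (vinylogous attack, five-membered ring closure or simple C-alkylation with loss of silicon) instead of closing ring B. The fallback sets out from 6 and returns at 12, changing the diene to a 1-siloxy-1,3-diene, a class with direct precedent in this cycloaddition. Triflate 6 would be formylated (Pd(PPh3)4, CO, Bu3SnH) to (3S)-2,3-dimethylcyclopent-1-ene-1-carbaldehyde F1. Et3SiOTf/Et3N would convert it into triethyl{[(3S)-3-methyl-2-methylidenecyclopentylidene]methoxy}silane F2, which would be combined with 3 under Rh2(OPiv)4 to give methyl (3S)-3-methyl-8-[(triethylsilyl)oxy]-6-[(triisopropylsilyl)oxy]-1,2,3,4,7,8-hexahydroazulene-5-carboxylate F3. Methanolysis of the secondary silyl ether (PPTS, MeOH) to methyl (3S)-8-hydroxy-3-methyl-6-[(triisopropylsilyl)oxy]-1,2,3,4,7,8-hexahydroazulene-5-carboxylate F4 and MnO2 oxidation of the allylic alcohol would give enone 12.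

Step 7. Hydride transfer to the tetrasubstituted enone may be slow, may go 1,2, or may lack facial control at C5. The fallback sets out from 12 and returns at 14. It replaces the hydrosilylation by a polar conjugate hydride addition with stoichiometric [(Ph3P)CuH]6 in the presence of Me3SiCl, giving methyl (3S,3aS)-3-methyl-6-[(triisopropylsilyl)oxy]-8-[(trimethylsilyl)oxy]-1,2,3,3a,4,7-hexahydroazulene-5-carboxylate F5. This is triflated with CsF/PhNTf2 to give 14.

Step 11. The resident C5 centre may erode the anti and enantiofacial selection, or the β,γ-alkene may drift into conjugation under the hydrogenation conditions. The fallback sets out from 15 and returns at 19, using substrate-directed reduction instead of catalyst control. MeLi would convert the ester of 15 into 2-[(3S,3aS)-3,8-dimethyl-6-[(triisopropylsilyl)oxy]-1,2,3,3a,4,7-hexahydroazulen-5-yl]propan-2-ol F6 while C8 is still masked. HF·pyridine would release (3S,3aS,5R)-5-(2-hydroxypropan-2-yl)-3,8-dimethyl-1,2,3,3a,4,5-hexahydroazulen-6(7H)-one F7, with C7 equilibrating to the epimer that has the side chain pseudo-equatorial. Evans–Saksena reduction with Me4NBH(OAc)3 would then deliver hydride to C8 from the face of the C11 alkoxyborohydride and give the trans diol 19.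

**Further compounds**
F1 | step 6 | (3S)-2,3-dimethylcyclopent-1-ene-1-carbaldehyde | O=CC1=C(C)[C@@H](C)CC1
F2 | step 6 | triethyl{[(3S)-3-methyl-2-methylidenecyclopentylidene]methoxy}silane | CC[Si](CC)(CC)OC=C1CC[C@H](C)C1=C
F3 | step 6 | methyl (3S)-3-methyl-8-[(triethylsilyl)oxy]-6-[(triisopropylsilyl)oxy]-1,2,3,4,7,8-hexahydroazulene-5-carboxylate | COC(=O)C1=C(O[Si](C(C)C)(C(C)C)C(C)C)CC(O[Si](CC)(CC)CC)C2=C(C1)[C@@H](C)CC2
F4 | step 6 | methyl (3S)-8-hydroxy-3-methyl-6-[(triisopropylsilyl)oxy]-1,2,3,4,7,8-hexahydroazulene-5-carboxylate | COC(=O)C1=C(O[Si](C(C)C)(C(C)C)C(C)C)CC(O)C2=C(C1)[C@@H](C)CC2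
F5 | step 7 | methyl (3S,3aS)-3-methyl-6-[(triisopropylsilyl)oxy]-8-[(trimethylsilyl)oxy]-1,2,3,3a,4,7-hexahydroazulene-5-carboxylate | COC(=O)C1=C(O[Si](C(C)C)(C(C)C)C(C)C)CC(O[Si](C)(C)C)=C2CC[C@H](C)[C@@H]2C1
F6 | step 11 | 2-[(3S,3aS)-3,8-dimethyl-6-[(triisopropylsilyl)oxy]-1,2,3,3a,4,7-hexahydroazulen-5-yl]propan-2-ol | CC(C)(O)C1=C(O[Si](C(C)C)(C(C)C)C(C)C)CC(C)=C2CC[C@H](C)[C@@H]2C1
F7 | step 11 | (3S,3aS,5R)-5-(2-hydroxypropan-2-yl)-3,8-dimethyl-1,2,3,3a,4,5-hexahydroazulen-6(7H)-one | O=C1CC(C)=C2CC[C@H](C)[C@@H]2C[C@@H]1C(C)(C)O
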